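## Retrosynthetic overview

1. The C8 ester is cut first: macrocyclic 8-alcohol plus a silyl-protected (2R,3R)-epoxy acid, made by Sharpless epoxidation of a 2-(silyloxymethyl)but-2-en-1-ol and oxidation.
2. The ten-membered ring is formed second and last, at C7–C8: a samarium diiodide ketyl radical from the C8 aldehyde adds to C7 of a 3-(acetoxymethyl)butenolide and acetate is lost. This also unveils the α-methylene lactone and sets C7 and C8.
3. The butenolide is formed first, by ring-closing metathesis of a 2-(acetoxymethyl)acrylate of the C6 divinyl carbinol; C5–C6 comes from an asymmetric Nozaki–Hiyama–Kishi coupling with acrolein.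
4. Open chain: E-C4=C5 by carboalumination–iodination of a terminal alkyne; C2–C3 by catalytic asymmetric propargylation of a Z-enal; Z-C1=C10 is taken from 4-methyl-5,6-dihydro-2H-pyran-2-one.

Assumption: atoms are labelled C1–C15 by germacranolide numbering (lactone oxygen on C6, acyloxy on C8, hydroxyl on C2, C13 the exocyclic methylene, side chain C1′–C5′), and each chiral chromium ligand is used as the enantiomer that gives the configuration stated.

## Route

Step 1
Reactants: 1 4-methyl-5,6-dihydro-2H-pyran-2-one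
Product: 3 (2Z)-N-methoxy-N,3-dimethyl-5-(triethylsilyloxy)pent-2-enamide, via hydroxy Weinreb amide 2 (not isolated)
Conditions: MeNH(OMe)·HCl, iPrMgCl, THF, −20 °C; then Et3SiCl, DMAP (5 mol %), 0 °C → rt
Reagents that add atoms: N,O-dimethylhydroxylamine hydrochloride (CNOC.Cl); chlorotriethylsilane (CC[Si](Cl)(CC)CC)
Why: Weinreb aminolysis of the lactone by the chloromagnesium amide opens the ring while the cis relationship of C2 and C9 across the trisubstituted olefin, fixed by the six-membered ring, is kept as the Z geometry, and silylation of the alkoxide in the same pot prevents relactonization.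

Step 2
Reactants: 3 (2Z)-N-methoxy-N,3-dimethyl-5-(triethylsilyloxy)pent-2-enamide
Product: 4 (2Z)-3-methyl-5-(triethylsilyloxy)pent-2-enal
Conditions: iBu2AlH, THF, −78 °C; aq. Rochelle salt
Reagents that add atoms: none
Why: Weinreb amide reduction stops at the chelated aluminium hemiaminal until work-up, so the Z-enal is obtained without over-reduction or Z/E isomerization at −78 °C.

Step 3
Reactants: 4 (2Z)-3-methyl-5-(triethylsilyloxy)pent-2-enal; 5 3-bromoprop-1-yne (propargyl bromide)
Product: 6 (4R,5Z)-6-methyl-8-(triethylsilyloxy)oct-5-en-1-yn-4-ol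
Conditions: CrCl2 (10 mol %), chiral oxazolinyl aryl sulfonamide ligand (11 mol %), Et3N (11 mol %), Mn, Cp2ZrCl2, LiCl, THF, 0 °C → rt
Reagents that add atoms: none
Why: Catalytic asymmetric Nozaki–Hiyama propargylation, in which the allenylchromium species formed from propargyl bromide adds through its γ-carbon to the Re face of the aldehyde under control of the chiral sulfonamide ligand, giving the homopropargylic alcohol and setting C2 as R.

Step 4
Reactants: 6 (4R,5Z)-6-methyl-8-(triethylsilyloxy)oct-5-en-1-yn-4-ol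
Product: 7 (4R,5Z)-4-(tert-butyldimethylsilyloxy)-6-methyl-8-(triethylsilyloxy)oct-5-en-1-yne
Conditions: tBuMe2SiCl, imidazole, DMF, rt
Reagents that add atoms: tert-butyl(chloro)dimethylsilane (CC(C)(C)[Si](C)(C)Cl)
Why: Standard silylation of the secondary allylic alcohol gives a TBS ether that outlasts the later selective removal of the primary triethylsilyl ether.

Step 5
Reactants: 7 (4R,5Z)-4-(tert-butyldimethylsilyloxy)-6-methyl-8-(triethylsilyloxy)oct-5-en-1-yne
Product: 9 (1E,4R,5Z)-4-(tert-butyldimethylsilyloxy)-1-iodo-2,6-dimethyl-8-(triethylsilyloxy)octa-1,5-diene, via alkenylalane 8 (not isolated)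
Conditions: Me3Al, Cp2ZrCl2 (25 mol %), ClCH2CH2Cl, 0 °C → rt; then I2, THF, −30 → 0 °C
Reagents that add atoms: trimethylaluminium (C[Al](C)C); iodine (II)
Why: Zirconium-catalysed Negishi carboalumination adds methyl and aluminium syn across the terminal alkyne with methyl on the internal carbon, and iodinolysis with retention fixes the C4=C5 olefin as E.

Step 6
Reactants: 9 (1E,4R,5Z)-4-(tert-butyldimethylsilyloxy)-1-iodo-2,6-dimethyl-8-(triethylsilyloxy)octa-1,5-diene; 10 prop-2-enal (acrolein)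
Product: 11 (3S,4E,7R,8Z)-7-(tert-butyldimethylsilyloxy)-5,9-dimethyl-11-(triethylsilyloxy)undeca-1,4,8-trien-3-ol
Conditions: CrCl2 (10 mol %), NiCl2(2,9-dimethyl-1,10-phenanthroline) (2 mol %), chiral oxazolinyl aryl sulfonamide ligand (11 mol %), Et3N (11 mol %), Mn, Cp2ZrCl2, LiCl, MeCN, rt
Reagents that add atoms: none
Why: Catalytic asymmetric Nozaki–Hiyama–Kishi coupling, in which the alkenylchromium reagent formed by nickel-to-chromium transmetalation adds 1,2 to acrolein with retention of olefin geometry and the chiral chromium complex sets C6 as the 3S carbinol independently of the remote C2 centre.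

Step 7
Reactants: 12 2-(bromomethyl)prop-2-enoic acid
Product: 13 2-(acetoxymethyl)prop-2-enoic acid
Conditions: NaOAc, AcOH, 70 °C
Reagents that add atoms: sodium acetate (CC(=O)[O-].[Na+])
Why: Acetate displaces the allylic bromide by an SN2 or SN2′ path, both giving the same product, and so installs the leaving group that is later expelled from C13.

Step 8
Reactants: 11 (3S,4E,7R,8Z)-7-(tert-butyldimethylsilyloxy)-5,9-dimethyl-11-(triethylsilyloxy)undeca-1,4,8-trien-3-ol; 13 2-(acetoxymethyl)prop-2-enoic acid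
Product: 14 (3S,4E,7R,8Z)-7-(tert-butyldimethylsilyloxy)-5,9-dimethyl-11-(triethylsilyloxy)undeca-1,4,8-trien-3-yl 2-(acetoxymethyl)prop-2-enoate
Conditions: iPrN=C=NiPr, DMAP (10 mol %), CH2Cl2, −20 → 0 °C
Reagents that add atoms: none
Why: Carbodiimide (Steglich) esterification at low temperature acylates the bis-allylic alcohol on oxygen without ionization, so C6 keeps its configuration.

Step 9
Reactants: 14 (3S,4E,7R,8Z)-7-(tert-butyldimethylsilyloxy)-5,9-dimethyl-11-(triethylsilyloxy)undeca-1,4,8-trien-3-yl 2-(acetoxymethyl)prop-2-enoate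
Product: 15 [(5R)-5-[(1E,4R,5Z)-4-(tert-butyldimethylsilyloxy)-2,6-dimethyl-8-(triethylsilyloxy)octa-1,5-dien-1-yl]-2-oxo-2,5-dihydrofuran-3-yl]methyl acetate
Conditions: second-generation Grubbs catalyst RuCl2(=CHPh)(H2IMes)(PCy3) (5 mol %), CH2Cl2 (5 mM), 40 °C
Reagents that add atoms: none
Why: Ring-closing metathesis, in which the ruthenium carbene initiates at the only monosubstituted olefin and closes onto the 1,1-disubstituted acrylate to give the five-membered butenolide while the trisubstituted olefins stay inert and C6 is untouched.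

Step 10
Reactants: 15 [(5R)-5-[(1E,4R,5Z)-4-(tert-butyldimethylsilyloxy)-2,6-dimethyl-8-(triethylsilyloxy)octa-1,5-dien-1-yl]-2-oxo-2,5-dihydrofuran-3-yl]methyl acetate
Product: 17 [(5R)-5-[(1E,4R,5Z)-4-(tert-butyldimethylsilyloxy)-2,6-dimethyl-8-oxoocta-1,5-dien-1-yl]-2-oxo-2,5-dihydrofuran-3-yl]methyl acetate, via primary alcohol 16 (not isolated)
Conditions: o-iodoxybenzoic acid (IBX, 3 equiv), DMSO, rt; used at once
Reagents that add atoms: none
Why: o-Iodoxybenzoic acid in DMSO removes a primary triethylsilyl ether in the presence of a TBS ether and oxidizes the freed alcohol to the aldehyde under base-free conditions, which protects the acidic C6–H of the butenolide and the β,γ-unsaturated aldehyde from isomerization.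

Step 11
Reactants: 17 [(5R)-5-[(1E,4R,5Z)-4-(tert-butyldimethylsilyloxy)-2,6-dimethyl-8-oxoocta-1,5-dien-1-yl]-2-oxo-2,5-dihydrofuran-3-yl]methyl acetate
Product: 18 (3aR,4R,6Z,8R,10E,11aR)-8-(tert-butyldimethylsilyloxy)-4-hydroxy-6,10-dimethyl-3-methylidene-3a,4,5,8,9,11a-hexahydrocyclodeca[b]furan-2(3H)-one
Conditions: SmI2 (2.5 equiv), tBuOH (2 equiv), THF, −78 → 0 °C, syringe-pump addition of 17 (final 2 mM); aq. NH4Cl at low temperature
Reagents that add atoms: none
Why: Proposed new method: single-electron reduction of the aldehyde gives a samarium ketyl radical that adds 10-exo-trig to the butenolide β-carbon C7 on the face anti to the C5 substituent at C6 (trans-fused lactone, C7 R), the resulting α-carbonyl radical is reduced to the samarium enolate which expels the C13 acetate to give the exocyclic methylene, and C8 is expected R because the samarium-bound ketyl oxygen lies over the lactone face, bridged to the lactone carbonyl and away from the CH2OAc arm, while C9 points outward toward C6; the closest known reactions are samarium diiodide ketyl–enoate couplings to γ-lactones, medium-ring ketyl–olefin cyclizations and β-acetoxy elimination from samarium enolates.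

Step 12
Reactants: 19 but-2-yn-1-ol
Product: 21 (2E)-2-({[tri(propan-2-yl)silyl]oxy}methyl)but-2-en-1-ol, via alkenylmagnesium chloride 20 (not isolated)
Conditions: iBuMgCl (2.2 equiv), Cp2TiCl2 (5 mol %), Et2O, 25 °C; then iPr3SiOCH2Cl, THF, 0 °C
Reagents that add atoms: (triisopropylsiloxy)methyl chloride (ClCO[Si](C(C)C)(C(C)C)C(C)C)
Why: Titanocene-catalysed hydromagnesiation (Sato) adds H and Mg syn across the propargylic alcohol with magnesium on C2, and the alkenyl Grignard is C-alkylated with retention by the reactive α-chloro ether, so the free hydroxymethyl ends cis and the silyloxymethyl trans to the methyl group.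

Step 13
Reactants: 21 (2E)-2-({[tri(propan-2-yl)silyl]oxy}methyl)but-2-en-1-ol
Product: 22 [(2R,3R)-3-methyl-2-({[tri(propan-2-yl)silyl]oxy}methyl)oxiran-2-yl]methanol
Conditions: Ti(OiPr)4 (10 mol %), L-(+)-diisopropyl tartrate (12 mol %), tBuOOH, 4 Å molecular sieves, CH2Cl2, −20 °C
Reagents that add atoms: tert-butyl hydroperoxide (CC(C)(C)OO)
Why: Sharpless asymmetric epoxidation, in which the L-(+)-tartrate titanium complex delivers oxygen to the olefin face that gives the (2R,3R) epoxide while the cis relationship of the methyl group and the carbinol carbon is carried over from the olefin.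

Step 14
Reactants: 22 [(2R,3R)-3-methyl-2-({[tri(propan-2-yl)silyl]oxy}methyl)oxiran-2-yl]methanol
Product: 23 (2R,3R)-3-methyl-2-({[tri(propan-2-yl)silyl]oxy}methyl)oxirane-2-carboxylic acid
Conditions: TEMPO (20 mol %), PhI(OAc)2 (2.2 equiv), MeCN/H2O (1:1), rt
Reagents that add atoms: water (O)
Why: Nitroxyl-catalysed oxidation with (diacetoxyiodo)benzene in aqueous acetonitrile takes the primary alcohol through the aldehyde hydrate to the acid without touching the epoxide or the silyl ether, and both stereocentres are retained.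

Step 15
Reactants: 23 (2R,3R)-3-methyl-2-({[tri(propan-2-yl)silyl]oxy}methyl)oxirane-2-carboxylic acid; 18 (3aR,4R,6Z,8R,10E,11aR)-8-(tert-butyldimethylsilyloxy)-4-hydroxy-6,10-dimethyl-3-methylidene-3a,4,5,8,9,11a-hexahydrocyclodeca[b]furan-2(3H)-one
Product: 25 (3aR,4R,6Z,8R,10E,11aR)-8-(tert-butyldimethylsilyloxy)-6,10-dimethyl-3-methylidene-2-oxo-2,3,3a,4,5,8,9,11a-octahydrocyclodeca[b]furan-4-yl (2R,3R)-3-methyl-2-({[tri(propan-2-yl)silyl]oxy}methyl)oxirane-2-carboxylate, via mixed anhydride 24 (not isolated)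
Conditions: 2,4,6-Cl3C6H2COCl, Et3N, toluene, rt; then 18, DMAP, toluene, rt → 40 °C
Reagents that add atoms: none
Why: Yamaguchi esterification, in which the mixed anhydride of the hindered quaternary acid is activated by DMAP and acylates the C8 alcohol with retention at C8 while the C2 oxygen and the side-chain hydroxyl stay silyl-protected.

Step 16
Reactants: 25 (3aR,4R,6Z,8R,10E,11aR)-8-(tert-butyldimethylsilyloxy)-6,10-dimethyl-3-methylidene-2-oxo-2,3,3a,4,5,8,9,11a-octahydrocyclodeca[b]furan-4-yl (2R,3R)-3-methyl-2-({[tri(propan-2-yl)silyl]oxy}methyl)oxirane-2-carboxylate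
Product: 26 (3aR,4R,6Z,8R,10E,11aR)-8-hydroxy-6,10-dimethyl-3-methylidene-2-oxo-2,3,3a,4,5,8,9,11a-octahydrocyclodeca[b]furan-4-yl (2R,3R)-2-(hydroxymethyl)-3-methyloxirane-2-carboxylate
Conditions: HF·pyridine, pyridine, THF, 0 °C → rt
Reagents that add atoms: none
Why: Fluoride-mediated cleavage of both silyl ethers with buffered HF·pyridine leaves the glycidic ester, the α-methylene lactone and the allylic alcohol intact and touches no stereocentre.

## Compound list

1 | 4-methyl-5,6-dihydro-2H-pyran-2-one | CC1=CC(=O)OCC1 | starting material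
2 | (2Z)-5-hydroxy-N-methoxy-N,3-dimethylpent-2-enamide (present in the flask as its magnesium alkoxide) | CON(C)C(=O)/C=C(/C)CCO | intermediate
3 | (2Z)-N-methoxy-N,3-dimethyl-5-(triethylsilyloxy)pent-2-enamide | CON(C)C(=O)/C=C(/C)CCO[Si](CC)(CC)CC | intermediate
4 | (2Z)-3-methyl-5-(triethylsilyloxy)pent-2-enal | O=C/C=C(/C)CCO[Si](CC)(CC)CC | intermediate
5 | 3-bromoprop-1-yne (propargyl bromide) | C#CCBr | starting material
6 | (4R,5Z)-6-methyl-8-(triethylsilyloxy)oct-5-en-1-yn-4-ol | C#CC[C@@H](O)/C=C(/C)CCO[Si](CC)(CC)CC | intermediate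
7 | (4R,5Z)-4-(tert-butyldimethylsilyloxy)-6-methyl-8-(triethylsilyloxy)oct-5-en-1-yne | C#CC[C@@H](O[Si](C)(C)C(C)(C)C)/C=C(/C)CCO[Si](CC)(CC)CC | intermediate
8 | dimethyl[(1E,4R,5Z)-4-(tert-butyldimethylsilyloxy)-2,6-dimethyl-8-(triethylsilyloxy)octa-1,5-dien-1-yl]alumane | C[Al](C)/C=C(\C)C[C@@H](O[Si](C)(C)C(C)(C)C)/C=C(/C)CCO[Si](CC)(CC)CC | intermediate
9 | (1E,4R,5Z)-4-(tert-butyldimethylsilyloxy)-1-iodo-2,6-dimethyl-8-(triethylsilyloxy)octa-1,5-diene | I/C=C(\C)C[C@@H](O[Si](C)(C)C(C)(C)C)/C=C(/C)CCO[Si](CC)(CC)CC | intermediate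
10 | prop-2-enal (acrolein) | C=CC=O | starting material
11 | (3S,4E,7R,8Z)-7-(tert-butyldimethylsilyloxy)-5,9-dimethyl-11-(triethylsilyloxy)undeca-1,4,8-trien-3-ol | C=C[C@H](O)/C=C(\C)C[C@@H](O[Si](C)(C)C(C)(C)C)/C=C(/C)CCO[Si](CC)(CC)CC | intermediate
12 | 2-(bromomethyl)prop-2-enoic acid | C=C(CBr)C(=O)O | starting material
13 | 2-(acetoxymethyl)prop-2-enoic acid | CC(=O)OCC(=C)C(=O)O | intermediate
14 | (3S,4E,7R,8Z)-7-(tert-butyldimethylsilyloxy)-5,9-dimethyl-11-(triethylsilyloxy)undeca-1,4,8-trien-3-yl 2-(acetoxymethyl)prop-2-enoate | C=C[C@H](OC(=O)C(=C)COC(C)=O)/C=C(\C)C[C@@H](O[Si](C)(C)C(C)(C)C)/C=C(/C)CCO[Si](CC)(CC)CC | intermediate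
15 | [(5R)-5-[(1E,4R,5Z)-4-(tert-butyldimethylsilyloxy)-2,6-dimethyl-8-(triethylsilyloxy)octa-1,5-dien-1-yl]-2-oxo-2,5-dihydrofuran-3-yl]methyl acetate | CC(=O)OCC1=C[C@H](OC1=O)/C=C(\C)C[C@@H](O[Si](C)(C)C(C)(C)C)/C=C(/C)CCO[Si](CC)(CC)CC | intermediate
16 | [(5R)-5-[(1E,4R,5Z)-4-(tert-butyldimethylsilyloxy)-8-hydroxy-2,6-dimethylocta-1,5-dien-1-yl]-2-oxo-2,5-dihydrofuran-3-yl]methyl acetate | CC(=O)OCC1=C[C@H](OC1=O)/C=C(\C)C[C@@H](O[Si](C)(C)C(C)(C)C)/C=C(/C)CCO | intermediate
17 | [(5R)-5-[(1E,4R,5Z)-4-(tert-butyldimethylsilyloxy)-2,6-dimethyl-8-oxoocta-1,5-dien-1-yl]-2-oxo-2,5-dihydrofuran-3-yl]methyl acetate | CC(=O)OCC1=C[C@H](OC1=O)/C=C(\C)C[C@@H](O[Si](C)(C)C(C)(C)C)/C=C(/C)CC=O | intermediate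
18 | (3aR,4R,6Z,8R,10E,11aR)-8-(tert-butyldimethylsilyloxy)-4-hydroxy-6,10-dimethyl-3-methylidene-3a,4,5,8,9,11a-hexahydrocyclodeca[b]furan-2(3H)-one | C=C1C(=O)O[C@@H]2/C=C(\C)C[C@@H](O[Si](C)(C)C(C)(C)C)/C=C(/C)C[C@@H](O)[C@@H]12 | intermediate
19 | but-2-yn-1-ol | CC#CCO | starting material
20 | chloromagnesium (2E)-2-(chloromagnesio)but-2-en-1-olate (H and Mg cis, methyl cis to the CH2O group) | C/C=C(\CO[Mg]Cl)[Mg]Cl | intermediate
21 | (2E)-2-({[tri(propan-2-yl)silyl]oxy}methyl)but-2-en-1-ol (free CH2OH cis to the methyl group) | C/C=C(\CO)CO[Si](C(C)C)(C(C)C)C(C)C | intermediate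
22 | [(2R,3R)-3-methyl-2-({[tri(propan-2-yl)silyl]oxy}methyl)oxiran-2-yl]methanol | OC[C@]1(CO[Si](C(C)C)(C(C)C)C(C)C)O[C@@H]1C | intermediate
23 | (2R,3R)-3-methyl-2-({[tri(propan-2-yl)silyl]oxy}methyl)oxirane-2-carboxylic acid | OC(=O)[C@]1(CO[Si](C(C)C)(C(C)C)C(C)C)O[C@@H]1C | intermediate
24 | (2R,3R)-3-methyl-2-({[tri(propan-2-yl)silyl]oxy}methyl)oxirane-2-carboxylic 2,4,6-trichlorobenzoic anhydride | O=C(OC(=O)c1c(Cl)cc(Cl)cc1Cl)[C@]1(CO[Si](C(C)C)(C(C)C)C(C)C)O[C@@H]1C | intermediate
25 | (3aR,4R,6Z,8R,10E,11aR)-8-(tert-butyldimethylsilyloxy)-6,10-dimethyl-3-methylidene-2-oxo-2,3,3a,4,5,8,9,11a-octahydrocyclodeca[b]furan-4-yl (2R,3R)-3-methyl-2-({[tri(propan-2-yl)silyl]oxy}methyl)oxirane-2-carboxylate | C=C1C(=O)O[C@@H]2/C=C(\C)C[C@@H](O[Si](C)(C)C(C)(C)C)/C=C(/C)C[C@@H](OC(=O)[C@]3(CO[Si](C(C)C)(C(C)C)C(C)C)O[C@@H]3C)[C@@H]12 | intermediate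
26 | (3aR,4R,6Z,8R,10E,11aR)-8-hydroxy-6,10-dimethyl-3-methylidene-2-oxo-2,3,3a,4,5,8,9,11a-octahydrocyclodeca[b]furan-4-yl (2R,3R)-2-(hydroxymethyl)-3-methyloxirane-2-carboxylate | C=C1C(=O)O[C@@H]2/C=C(\C)C[C@@H](O)/C=C(/C)C[C@@H](OC(=O)[C@]3(CO)O[C@@H]3C)[C@@H]12 | target

## Step count and risk

Total step count: 16. Longest linear sequence: 12 (steps 1–6, 8–11, 15, 16).

Three steps most likely to fail:

Step 11 (ketyl macrocyclization; both the ten-membered ring closure and the C8 configuration are at stake). The fallback sets out from 17 and forms the same C7–C8 bond by a polar allylation through a closed transition state. Pd(PPh3)4 with InI turns the allylic acetate into an allylindium species that adds through the ring carbon C7 to the aldehyde by a six-membered chair. With the C6 substituent held trans on the cyclic allyl unit, this should give the anti product, the C8-epimeric macrocyclic alcohol F1. Mitsunobu esterification of F1 with acid 23 (PPh3, diisopropyl azodicarboxylate, toluene) inverts C8 and comes back to the route at 25.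

Step 6 (asymmetric chromium-mediated coupling with acrolein; C6 depends on catalyst control alone). The fallback sets out from 9 and reverses the polarity at C6. Iodine–lithium exchange (tBuLi, Et2O, −78 °C) and DMF give the dienal F2. Addition of trimethylsilylacetylene under a dinuclear zinc–ProPhenol catalyst (Et2Zn, ligand enantiomer chosen for the 3R alcohol) gives the silylated propargylic alcohol F3. K2CO3 in MeOH removes the C-silyl group to give the terminal alkynol F4. Lindlar semihydrogenation (Pd/CaCO3 poisoned with Pb(OAc)2, quinoline, H2) comes back to the route at 11.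

Step 12 (C-alkylation of the hydromagnesiation product with the silyloxymethyl chloride; O-alkylation of the alkoxide may compete). The fallback sets out from 19 and swaps the roles of the two hydroxymethyl carbons. Ruthenium-catalysed trans-hydrostannation ([Cp*RuCl]4, Bu3SnH, CH2Cl2) puts tin on the carbon next to the carbinol and cis to the methyl group, giving the (Z)-2-stannyl alcohol F5. Silylation (iPr3SiCl, imidazole) gives its TIPS ether F6. Tin–lithium exchange (nBuLi, THF, −78 °C) and formaldehyde install the free hydroxymethyl cis to the methyl group and come back to the route at 21.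

## Further compounds

F1 | step 11 | (3aR,4S,6Z,8R,10E,11aR)-8-(tert-butyldimethylsilyloxy)-4-hydroxy-6,10-dimethyl-3-methylidene-3a,4,5,8,9,11a-hexahydrocyclodeca[b]furan-2(3H)-one (C8 epimer of 18) | C=C1C(=O)O[C@@H]2/C=C(\C)C[C@@H](O[Si](C)(C)C(C)(C)C)/C=C(/C)C[C@H](O)[C@@H]12
F2 | step 6 | (2E,5R,6Z)-5-(tert-butyldimethylsilyloxy)-3,7-dimethyl-9-(triethylsilyloxy)nona-2,6-dienal | O=C/C=C(\C)C[C@@H](O[Si](C)(C)C(C)(C)C)/C=C(/C)CCO[Si](CC)(CC)CC
F3 | step 6 | (3R,4E,7R,8Z)-7-(tert-butyldimethylsilyloxy)-5,9-dimethyl-11-(triethylsilyloxy)-1-(trimethylsilyl)undeca-4,8-dien-1-yn-3-ol | C[Si](C)(C)C#C[C@H](O)/C=C(\C)C[C@@H](O[Si](C)(C)C(C)(C)C)/C=C(/C)CCO[Si](CC)(CC)CC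
F4 | step 6 | (3R,4E,7R,8Z)-7-(tert-butyldimethylsilyloxy)-5,9-dimethyl-11-(triethylsilyloxy)undeca-4,8-dien-1-yn-3-ol | C#C[C@H](O)/C=C(\C)C[C@@H](O[Si](C)(C)C(C)(C)C)/C=C(/C)CCO[Si](CC)(CC)CC
F5 | step 12 | (2Z)-2-(tributylstannyl)but-2-en-1-ol | C/C=C(/CO)[Sn](CCCC)(CCCC)CCCC
F6 | step 12 | tributyl[(2Z)-1-{[tri(propan-2-yl)silyl]oxy}but-2-en-2-yl]stannane | C/C=C(/CO[Si](C(C)C)(C(C)C)C(C)C)[Sn](CCCC)(CCCC)CCCC
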